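**Plan**
- Retrosynthesis: the two C2'–OMe ethers and the O–Si bond are cut last. Each benzene ring is then cut at C5'–C6', C1'–C2' and C2'–C3', leaving per ring a terminal alkyne, one CO and a methoxy(1-methoxyvinyl)carbene on chromium.
- Enabling feature: each ring has oxygen at C2' and C5' para to one another plus OMe at C4', the 4-alkoxyphenol pattern that a Dötz benzannulation produces. Two identical rings sit on the one methine carbon C1, so a single 3-substituted penta-1,4-diyne carries both alkynes.
- The diyne is cut at its two C1–alkynyl bonds back to the carboxyl carbon of methyl (R)-lactate (alkynyl Grignard addition, then Nicholas alkynylation).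
- Forward: lactate → silyloxy aldehyde → propargylic acetate → cobalt-mediated second alkynylation → skipped diyne. Both arene rings then form together in one twofold benzannulation, and O-methylation and desilylation finish.
- Stereochemistry: the only stereocentre, C2 (R), is the lactate carbinol carbon, carried through as its TBS ether. C1 bears two identical aryl groups and is not stereogenic.

Key step: step 9

Remark (assumption): locants are C1 (methine), C2 (carbinol), C3 (methyl) and C1'–C6' in each ring with C1' on C1. In SMILES, CO ligands and π-bound chromium are written as separate components.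

**Step 1**
Reactants: 1 methyl (R)-lactate
Product: 2 methyl (R)-2-[(tert-butyldimethylsilyl)oxy]propanoate
Conditions: TBSCl, imidazole, DMF, 0 °C → rt
Reagents that add atoms: tert-butyldimethylsilyl chloride, CC(C)(C)[Si](C)(C)Cl
Why: Imidazole-promoted O-silylation of a secondary alcohol (silyl ether formation) is routine for lactate esters and does not touch the stereocentre.

**Step 2**
Reactants: 2 methyl (R)-2-[(tert-butyldimethylsilyl)oxy]propanoate
Product: 3 (R)-2-[(tert-butyldimethylsilyl)oxy]propanal
Conditions: i-Bu2AlH, CH2Cl2, −78 °C; MeOH, then aq. potassium sodium tartrate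
Reagents that add atoms: none
Why: Partial ester reduction by i-Bu2AlH stops at the aluminium hemiacetal at −78 °C and releases the α-silyloxy aldehyde only on work-up, so over-reduction and epimerisation at C2 should be avoided if 3 is used at once.

**Step 3**
Reactants: 3 (R)-2-[(tert-butyldimethylsilyl)oxy]propanal; 4 ethynyltrimethylsilane
Product: 7 (3RS,4R)-4-[(tert-butyldimethylsilyl)oxy]-1-(trimethylsilyl)pent-1-yn-3-yl acetate (both C3 epimers), via [(trimethylsilyl)ethynyl]magnesium bromide 5 (not isolated), via bromomagnesium propargylic alkoxide 6 (not isolated)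
Conditions: 4, EtMgBr, THF, 0 °C → rt; 3, −78 → 0 °C; then Ac2O, 0 °C → rt
Reagents that add atoms: acetic anhydride, CC(=O)OC(C)=O
Why: Grignard 1,2-addition of the alkynylmagnesium bromide (from deprotonation of 4 by EtMgBr) to the aldehyde, followed by in situ O-acetylation of the magnesium alkoxide, which is little prone to 1,2-silyl migration; the new C3 centre should form as an epimer mixture, which is immaterial because C3 is ionised in step 5 and ends up bearing two identical alkynyl groups.

**Step 4**
Reactants: 7 (3RS,4R)-4-[(tert-butyldimethylsilyl)oxy]-1-(trimethylsilyl)pent-1-yn-3-yl acetate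
Product: 8 Co2(CO)6 complex of the C≡C bond of 7 (dicobalt hexacarbonyl alkyne complex)
Conditions: Co2(CO)8, CH2Cl2, rt
Reagents that add atoms: dicobalt octacarbonyl, [Co].[Co].[C-]#[O+].[C-]#[O+].[C-]#[O+].[C-]#[O+].[C-]#[O+].[C-]#[O+].[C-]#[O+].[C-]#[O+]
Why: Alkyne complexation by Co2(CO)8 with loss of two CO is fast and general for silylalkynes and installs the cluster that will stabilise the propargylic cation.

**Step 5**
Reactants: 8 Co2(CO)6 complex of acetate 7; 4 ethynyltrimethylsilane
Product: 12 Co2(CO)6 complex (on one C≡C) of (R)-tert-butyldimethyl{[5-(trimethylsilyl)-3-[(trimethylsilyl)ethynyl]pent-4-yn-2-yl]oxy}silane, via lithium (trimethylsilyl)acetylide 9 (not isolated), via tris[(trimethylsilyl)ethynyl]aluminium 10 (not isolated), via cobalt-stabilised propargylic cation 11 (not isolated)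
Conditions: 4, n-BuLi, Et2O/hexane, 0 °C, then AlCl3 (1/3 equiv); 8, BF3·OEt2, CH2Cl2, −78 °C, then the alane, −78 → 0 °C; aq. NaHCO3
Reagents that add atoms: none
Why: Nicholas reaction: BF3 ionises the acetate to the Co2(CO)6-stabilised propargylic cation, which alkynylaluminium reagents attack only at the propargylic carbon (no allene), the established cobalt route to 1,4-diynes; C3 of 12 is stereogenic only because one alkyne is complexed, and both epimers converge in step 6.

**Step 6**
Reactants: 12 Co2(CO)6 complex of the bis-silylated diyne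
Product: 13 (R)-tert-butyldimethyl{[5-(trimethylsilyl)-3-[(trimethylsilyl)ethynyl]pent-4-yn-2-yl]oxy}silane
Conditions: (NH4)2Ce(NO3)6, acetone, −78 → 0 °C
Reagents that add atoms: none
Why: Oxidative demetallation of alkyne–Co2(CO)6 complexes by tetravalent cerium is the standard close of a Nicholas sequence and is fast enough at low temperature to spare the TBS ether and the C–Si bonds.

**Step 7**
Reactants: 13 (R)-tert-butyldimethyl{[5-(trimethylsilyl)-3-[(trimethylsilyl)ethynyl]pent-4-yn-2-yl]oxy}silane
Product: 14 (R)-tert-butyl[(3-ethynylpent-4-yn-2-yl)oxy]dimethylsilane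
Conditions: AgNO3 (20 mol %), CH2Cl2/MeOH/H2O, rt
Reagents that add atoms: none
Why: Silver-catalysed protodesilylation of alkynyl–SiMe3 bonds runs near neutrality, so the doubly propargylic C–H should not be deprotonated (no isomerisation to an allene) and the TBS ether should survive.

**Step 8**
Reactants: 15 methyl vinyl ether; 16 chromium hexacarbonyl
Product: 19 pentacarbonyl[methoxy(1-methoxyethenyl)carbene]chromium (zerovalent chromium), via 1-methoxyvinyllithium 17 (not isolated), via lithium acylchromate 18 (not isolated)
Conditions: 15, t-BuLi, THF/pentane, −78 → 0 °C; Cr(CO)6, Et2O, 0 °C → rt; then Me3OBF4, CH2Cl2, 0 °C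
Reagents that add atoms: trimethyloxonium tetrafluoroborate, C[O+](C)C.F[B-](F)(F)F
Why: Fischer carbene synthesis: the α-lithiated enol ether adds to a CO ligand of Cr(CO)6 and the acylchromate is O-methylated by the oxonium salt; the α-substituent on the vinyl group, as in the stable isopropenyl and dihydropyranyl analogues, should keep the complex from polymerising.

**Step 9**
Reactants: 14 (R)-tert-butyl[(3-ethynylpent-4-yn-2-yl)oxy]dimethylsilane; 19 pentacarbonyl[methoxy(1-methoxyethenyl)carbene]chromium
Product: 21 2,2'-[(2R)-2-[(tert-butyldimethylsilyl)oxy]propane-1,1-diyl]bis(4,5-dimethoxyphenol), via bis[Cr(CO)3] arene complex 20 (not isolated)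
Conditions: 19 (2.4 equiv), degassed THF (0.05 M in 14), 50 °C, Ar; then air, rt, filtration through Celite
Reagents that add atoms: none
Why: Dötz benzannulation run twice: loss of one CO from 19 lets each terminal alkyne of 14 insert into the Cr=C bond with its CH terminus on the carbene carbon (C5'–C6'), a CO ligand then inserts at the substituted alkyne carbon (C1'–C2') to give a chromium-bound dienylketene, which closes onto the vinyl CH2 (C2'–C3') and tautomerises to the Cr(CO)3-bound phenol, and air then strips the zerovalent chromium to release 21. The closest known reaction type is the benzannulation of alkenyl(alkoxy)carbene chromium complexes, α-alkoxyalkenyl ones included, with terminal alkynes and its twofold use on diynes. Each of the two benzene rings is closed by a 6π electrocyclic ring closure of the dienylketene, so the carbene carbon, its α-carbon and one CO deliver C5'–OMe, C4'–OMe and C2'–OH. No stereocentre is created, since C1 receives two identical aryl groups and the lactate-derived C2 is untouched under these neutral conditions. The step needs regioselective insertion (side chain ortho to the phenol oxygen) and the phenol channel over cyclobutenone, furan or two-alkyne products; the steric bias of a monosubstituted alkyne should secure the first, an alkenyl chromium complex in THF at moderate dilution the second, while the one-carbon spacing of the alkynes excludes an intramolecular second insertion (it would need a three-membered ring) and the excess of 19 drives the second ring to completion.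

**Step 10**
Reactants: 21 2,2'-[(2R)-2-[(tert-butyldimethylsilyl)oxy]propane-1,1-diyl]bis(4,5-dimethoxyphenol)
Product: 22 (R)-tert-butyl{[1,1-bis(2,4,5-trimethoxyphenyl)propan-2-yl]oxy}dimethylsilane
Conditions: MeI, K2CO3, acetone, 50 °C, Ar
Reagents that add atoms: iodomethane, CI
Why: Williamson etherification of the two phenols with MeI/K2CO3; the silyl group should stay on the secondary oxygen because transfer to a phenoxide would be uphill, and no carbon acid is present.

**Step 11**
Reactants: 22 (R)-tert-butyl{[1,1-bis(2,4,5-trimethoxyphenyl)propan-2-yl]oxy}dimethylsilane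
Product: 23 (R)-1,1-bis(2,4,5-trimethoxyphenyl)propan-2-ol
Conditions: n-Bu4NF, THF, rt (warming to 50 °C if slow)
Reagents that add atoms: none
Why: Fluoride cleavage of the Si–O bond (silyl ether deprotection) is non-acidic, so the carbinol next to two electron-rich aryl groups should not ionise and C2 keeps its R configuration.

**Compound list**
1 | methyl (R)-lactate | C[C@@H](O)C(=O)OC | starting material
2 | methyl (R)-2-[(tert-butyldimethylsilyl)oxy]propanoate | COC(=O)[C@@H](C)O[Si](C)(C)C(C)(C)C | intermediate
3 | (R)-2-[(tert-butyldimethylsilyl)oxy]propanal | O=C[C@@H](C)O[Si](C)(C)C(C)(C)C | intermediate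
4 | ethynyltrimethylsilane | C#C[Si](C)(C)C | starting material
5 | [(trimethylsilyl)ethynyl]magnesium bromide | C[Si](C)(C)C#C[Mg]Br | intermediate
6 | bromomagnesium (3RS,4R)-4-[(tert-butyldimethylsilyl)oxy]-1-(trimethylsilyl)pent-1-yn-3-olate | Br[Mg]OC(C#C[Si](C)(C)C)[C@@H](C)O[Si](C)(C)C(C)(C)C | intermediate
7 | (3RS,4R)-4-[(tert-butyldimethylsilyl)oxy]-1-(trimethylsilyl)pent-1-yn-3-yl acetate | CC(=O)OC(C#C[Si](C)(C)C)[C@@H](C)O[Si](C)(C)C(C)(C)C | intermediate
8 | Co2(CO)6 complex of the C≡C bond of 7 | C[Si](C)(C)C12[Co]3[Co]1C23C(OC(C)=O)[C@@H](C)O[Si](C)(C)C(C)(C)C.[C-]#[O+].[C-]#[O+].[C-]#[O+].[C-]#[O+].[C-]#[O+].[C-]#[O+] | intermediate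
9 | lithium (trimethylsilyl)acetylide | [Li]C#C[Si](C)(C)C | intermediate
10 | tris[(trimethylsilyl)ethynyl]aluminium | C[Si](C)(C)C#C[Al](C#C[Si](C)(C)C)C#C[Si](C)(C)C | intermediate
11 | Co2(CO)6-stabilised (4R)-4-[(tert-butyldimethylsilyl)oxy]-1-(trimethylsilyl)pent-1-yn-3-ylium acetoxytrifluoroborate | C[Si](C)(C)C12[Co]3[Co]1C23[CH+][C@@H](C)O[Si](C)(C)C(C)(C)C.CC(=O)O[B-](F)(F)F.[C-]#[O+].[C-]#[O+].[C-]#[O+].[C-]#[O+].[C-]#[O+].[C-]#[O+] | intermediate
12 | Co2(CO)6 complex (one C≡C, both C3 epimers) of the bis-silylated diyne 13 | C[Si](C)(C)C12[Co]3[Co]1C23C(C#C[Si](C)(C)C)[C@@H](C)O[Si](C)(C)C(C)(C)C.[C-]#[O+].[C-]#[O+].[C-]#[O+].[C-]#[O+].[C-]#[O+].[C-]#[O+] | intermediate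
13 | (R)-tert-butyldimethyl{[5-(trimethylsilyl)-3-[(trimethylsilyl)ethynyl]pent-4-yn-2-yl]oxy}silane | C[Si](C)(C)C#CC(C#C[Si](C)(C)C)[C@@H](C)O[Si](C)(C)C(C)(C)C | intermediate
14 | (R)-tert-butyl[(3-ethynylpent-4-yn-2-yl)oxy]dimethylsilane | C#CC(C#C)[C@@H](C)O[Si](C)(C)C(C)(C)C | intermediate
15 | methyl vinyl ether | C=COC | starting material
16 | chromium hexacarbonyl | [Cr].[C-]#[O+].[C-]#[O+].[C-]#[O+].[C-]#[O+].[C-]#[O+].[C-]#[O+] | starting material
17 | 1-methoxyvinyllithium | [Li]C(=C)OC | intermediate
18 | lithium pentacarbonyl[(1-methoxyethenyl)(oxido)methylidene]chromate | [Li+].[O-]C(=[Cr])C(OC)=C.[C-]#[O+].[C-]#[O+].[C-]#[O+].[C-]#[O+].[C-]#[O+] | intermediate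
19 | pentacarbonyl[methoxy(1-methoxyethenyl)carbene]chromium (zerovalent chromium) | COC(=[Cr])C(OC)=C.[C-]#[O+].[C-]#[O+].[C-]#[O+].[C-]#[O+].[C-]#[O+] | intermediate
20 | bisphenol 21 with a Cr(CO)3 unit η6-bound to each arene ring | C[C@@H](O[Si](C)(C)C(C)(C)C)C(c1cc(OC)c(OC)cc1O)c1cc(OC)c(OC)cc1O.[Cr].[Cr].[C-]#[O+].[C-]#[O+].[C-]#[O+].[C-]#[O+].[C-]#[O+].[C-]#[O+] | intermediate
21 | 2,2'-[(2R)-2-[(tert-butyldimethylsilyl)oxy]propane-1,1-diyl]bis(4,5-dimethoxyphenol) | C[C@@H](O[Si](C)(C)C(C)(C)C)C(c1cc(OC)c(OC)cc1O)c1cc(OC)c(OC)cc1O | intermediate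
22 | (R)-tert-butyl{[1,1-bis(2,4,5-trimethoxyphenyl)propan-2-yl]oxy}dimethylsilane | C[C@@H](O[Si](C)(C)C(C)(C)C)C(c1cc(OC)c(OC)cc1OC)c1cc(OC)c(OC)cc1OC | intermediate
23 | (R)-1,1-bis(2,4,5-trimethoxyphenyl)propan-2-ol | COc1cc(OC)c(C(c2cc(OC)c(OC)cc2OC)[C@@H](C)O)cc1OC | target

**Step count and risks**
Total: 11 steps. Longest linear sequence: 10 steps (steps 1–7 and 9–11 from 1); step 8 is a one-step branch.

Steps most likely to fail:

1. Step 9 (twofold benzannulation). The second ring may not close before the electron-rich vinylcarbene decomposes or oligomerises at 50 °C. The terminal alkynes may be drawn into two-alkyne or oligomer channels. Demetallation in air may over-oxidise the 4-alkoxyphenols towards quinones. Fallback without chromium: setting out from 3, 1-bromo-2,4,5-trimethoxybenzene is lithiated (n-BuLi, THF, −78 °C) to 2,4,5-trimethoxyphenyllithium F1, which adds to 3 to give (1RS,2R)-2-[(tert-butyldimethylsilyl)oxy]-1-(2,4,5-trimethoxyphenyl)propan-1-ol F2. Friedel–Crafts benzylation of 1,2,4-trimethoxybenzene with F2 (catalytic Bi(OTf)3, CH2Cl2, 0 °C), at its most nucleophilic position C5, should give 22 directly. The route is rejoined at 22.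

2. Step 5 (Nicholas alkynylation). The long-lived cation may lose the C2 proton to give an enyne, suffer a 1,2-hydride shift towards the silyloxy carbon, or lose the TBS group to BF3 before the alane captures it. Fallback without cobalt: setting out from 3, addition of the Grignard reagent 5 with aqueous NH4Cl quench gives (3RS,4R)-4-[(tert-butyldimethylsilyl)oxy]-1-(trimethylsilyl)pent-1-yn-3-ol F3. Mesylation (MsCl, Et3N, CH2Cl2, −20 °C) gives the methanesulfonate F4. Dimethyl[(trimethylsilyl)ethynyl]aluminium F5, made from 9 and Me2AlCl, should then displace the aluminium-activated sulfonate within a contact ion pair (CH2Cl2/hexane, 0 °C → rt), a known direct coupling of alkynylalanes with propargylic sulfonates to skipped diynes. The route is rejoined at 13.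

3. Step 8 (carbene complex). The hard oxonium salt may attack the electron-rich enol ether and start cationic oligomerisation, or the acylchromate may decompose during alkylation. Fallback by acylation and alcoholysis: setting out from 15 and 16 through the same lithium acylchromate 18, cation exchange with Me4NBr in water gives the isolable tetramethylammonium acylchromate F6. AcBr in CH2Cl2 at −40 °C converts it into pentacarbonyl[acetoxy(1-methoxyethenyl)carbene]chromium F7, and MeOH at −40 → 0 °C exchanges acetate for methoxide. The route is rejoined at 19.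

**Further compounds**
F1 | step 9 | 2,4,5-trimethoxyphenyllithium | [Li]c1cc(OC)c(OC)cc1OC
F2 | step 9 | (1RS,2R)-2-[(tert-butyldimethylsilyl)oxy]-1-(2,4,5-trimethoxyphenyl)propan-1-ol | OC(c1cc(OC)c(OC)cc1OC)[C@@H](C)O[Si](C)(C)C(C)(C)C
F3 | step 5 | (3RS,4R)-4-[(tert-butyldimethylsilyl)oxy]-1-(trimethylsilyl)pent-1-yn-3-ol | OC(C#C[Si](C)(C)C)[C@@H](C)O[Si](C)(C)C(C)(C)C
F4 | step 5 | (3RS,4R)-4-[(tert-butyldimethylsilyl)oxy]-1-(trimethylsilyl)pent-1-yn-3-yl methanesulfonate | CS(=O)(=O)OC(C#C[Si](C)(C)C)[C@@H](C)O[Si](C)(C)C(C)(C)C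
F5 | step 5 | dimethyl[(trimethylsilyl)ethynyl]aluminium | C[Al](C)C#C[Si](C)(C)C
F6 | step 8 | tetramethylammonium pentacarbonyl[(1-methoxyethenyl)(oxido)methylidene]chromate | C[N+](C)(C)C.[O-]C(=[Cr])C(OC)=C.[C-]#[O+].[C-]#[O+].[C-]#[O+].[C-]#[O+].[C-]#[O+]
F7 | step 8 | pentacarbonyl[acetoxy(1-methoxyethenyl)carbene]chromium | CC(=O)OC(=[Cr])C(OC)=C.[C-]#[O+].[C-]#[O+].[C-]#[O+].[C-]#[O+].[C-]#[O+]
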